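**Retrosynthetic overview**

1. Amaurone B ⇒ Stille union (side-chain Cd–Ce bond) of the ring-bearing (E,E)-dienyl iodide 26 with the pyranone alkenylstannane 37. The 2-methoxy-4-pyranone ring is built in its own fragment from methyl 2-methyl-3-oxopentanoate (30) and (E)-3-iodo-2-methylacrylic acid (29).
2. 26 ⇒ Takai and Wittig olefinations of ring aldehyde 24 ⇒ C4/C6 diacetate of the all-β tetraol 21 ⇒ hydroxyl-directed osmylation and singlet-oxygen [4+2] on cyclohexadiene 17.
3. Ring order: the carbocycle is closed first, by disrotatory 6π electrocyclisation of trienoyl oxazolidinone 13 to cis-diene 15 (ring C1–C2 bond); the pyranone ring is closed separately (step 19) and joined last.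
4. 13 ⇒ Negishi coupling of the (2E,4Z)-iododienoyl imide 9 with the alkenylzinc from but-2-yne; 9 ⇒ Horner–Wadsworth–Emmons reaction of (Z)-3-iodo-2-methylpropenal 4 (from propargyl alcohol) with auxiliary phosphonate 8.
5. Feature used: in the cyclohexane ring (C1 side chain, C2 CHMe, C3 CMeOH, C4 CHOAc, C5 CMeOH, C6 CHOAc) the carbon substituents at C1 and C2 are cis on one face (α), and the oxygens at C3, C4, C5 and C6 all lie on the other face (β).

Key step: step 6

Numbering used: ring C1–C6 and faces α/β as in line 5; side-chain carbons Ca (on C1) to Cf (on the pyranone); triene acyl chain C1' (C=O) to C8'.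
Assumption (chemistry): triene 13 is taken to be stable towards uncatalysed ring closure at or below room temperature, as is usual for alkyl-substituted (E,Z,E)-trienes, so that closure takes place only in the aluminium chelate.

**Route**

Step 1
Reactants: 1 propargyl alcohol
Product: 3 (Z)-3-iodo-2-methylprop-2-en-1-ol, via magnesacycle 2 (not isolated)
Conditions: MeMgBr (2.5 equiv), CuI (10 mol%), THF, −10 °C → rt; then I2, −10 °C; aq. NH4Cl
Reagents that add atoms: methylmagnesium bromide C[Mg]Br; iodine II
Why: CuI-catalysed anti-carbomagnesiation of the propargylic alkoxide puts methyl on C2 and magnesium on C3 cis to the CH2O group through a five-membered chelate, and iodinolysis with retention gives the Z-iodoalkene.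

Step 2
Reactants: 3 (Z)-3-iodo-2-methylprop-2-en-1-ol
Product: 4 (Z)-3-iodo-2-methylprop-2-enal
Conditions: MnO2 (activated, excess), CH2Cl2, rt, dark; used crude
Reagents that add atoms: none
Why: Heterogeneous MnO2 oxidation of an allylic alcohol is neutral, so the Z-iodoalkene should not isomerise before the volatile aldehyde is used.

Step 3
Reactants: 5 (R)-4-benzyl-2-oxazolidinone; 6 diethylphosphonoacetic acid
Product: 8 diethyl {2-[(4R)-4-benzyl-2-oxo-1,3-oxazolidin-3-yl]-2-oxoethyl}phosphonate, via mixed pivalic anhydride 7 (not isolated)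
Conditions: 6, PivCl, Et3N, THF, −20 °C; then LiCl, 5, rt
Reagents that add atoms: none
Why: N-Acylation of an oxazolidinone by a mixed pivalic anhydride under LiCl/Et3N activation is a standard imide synthesis that needs no strong base.

Step 4
Reactants: 4 (Z)-3-iodo-2-methylprop-2-enal; 8 auxiliary phosphonate
Product: 9 (4R)-4-benzyl-3-[(2E,4Z)-5-iodo-4-methylpenta-2,4-dienoyl]-1,3-oxazolidin-2-one
Conditions: LiCl, iPr2NEt, MeCN, 0 °C → rt, dark
Reagents that add atoms: none
Why: The Masamune–Roush variant of the Horner–Wadsworth–Emmons olefination should give the 2E enoyl imide under amine-base conditions mild enough to keep the Z-iodoalkene intact.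

Step 5
Reactants: 9 (2E,4Z)-iododienoyl imide; 10 but-2-yne
Product: 13 (4R)-4-benzyl-3-[(2E,4Z,6E)-4,6-dimethylocta-2,4,6-trienoyl]-1,3-oxazolidin-2-one, via alkenylzirconocene chloride 11 (not isolated), via alkenylzinc chloride 12 (not isolated)
Conditions: 10 (1.5 equiv), Cp2Zr(H)Cl (1.2 equiv), THF, rt; then ZnCl2 (1.2 equiv), 9 (1.0 equiv), Pd(PPh3)4 (5 mol%), 0 °C → rt, dark
Reagents that add atoms: none
Why: Syn-hydrozirconation of the symmetrical alkyne, Zr-to-Zn transmetalation and Negishi cross-coupling all proceed with retention at the alkenyl carbons, so 4Z comes from 9 and 6E from the syn addition, under neutral conditions that spare the imide and keep the triene cold.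

Step 6
Reactants: 13 (2E,4Z,6E)-trienoyl oxazolidinone
Product: 15 (4R)-4-benzyl-3-{[(1S,6S)-3,5,6-trimethylcyclohexa-2,4-dien-1-yl]carbonyl}-1,3-oxazolidin-2-one, via dimethylaluminium chelate 14 (not isolated)
Conditions: Me2AlCl (2.0 equiv), CH2Cl2, −78 → 0 °C; aq. potassium sodium tartrate
Reagents that add atoms: none
Why: Proposed new method: Me2AlCl should bind both imide carbonyls of 13 as a cationic chelate (14), which holds the enoyl unit s-cis and coplanar with the oxazolidinone and lowers the triene LUMO, so that the helical s-cis,s-cis conformer closes by a concerted, thermally allowed disrotatory 6π electrocyclisation that forms the ring C1–C2 bond (C2'–C7') and the six-membered carbocycle below the temperature of the uncatalysed reaction. The closest known reaction types are the thermal and Me2AlCl-accelerated 6π electrocyclisations of acceptor-substituted hexatrienes and the chelate-controlled Diels–Alder reactions of N-enoyl oxazolidinones, from which the facial model is taken; control of the sense of disrotation by an auxiliary has no direct precedent. The carbocycle closes in the disrotatory mode, and because the acyl group (2E) and the C8' methyl (6E) are both outward substituents they must finish on the same face, so the cis C1/C2 relationship follows from orbital symmetry and olefin geometry alone. The absolute configuration is assigned to the (R)-benzyl group, which in the chelate lies over the Si face of C2' and leaves only the Re face open to C7', giving (S) at C1 and hence (S) at C2. The step needs a choice between two mirror-image helical transition states and survival of the 4Z olefin; the rigid two-point chelate is meant to secure the first and the low temperature with short contact to the Lewis acid the second.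

Step 7
Reactants: 15 cis-cyclohexadiene acyl oxazolidinone
Product: 16 [(1S,6S)-3,5,6-trimethylcyclohexa-2,4-dien-1-yl]methanol
Conditions: LiBH4, MeOH (1 equiv), THF, 0 °C
Reagents that add atoms: none
Why: Reductive cleavage of the N-acyl oxazolidinone with LiBH4 attacks the exocyclic carbonyl, releases the auxiliary and, being non-basic, should not epimerise C1 or touch the diene.

Step 8
Reactants: 16 dienyl methanol
Product: 17 tert-butyl(dimethyl){[(1S,6S)-3,5,6-trimethylcyclohexa-2,4-dien-1-yl]methoxy}silane
Conditions: TBSCl, imidazole, CH2Cl2, rt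
Reagents that add atoms: tert-butyldimethylsilyl chloride CC(C)(C)[Si](C)(C)Cl
Why: Standard silylation of a primary alcohol masks the hydroxyl so that it cannot steer the later osmylation to the α face.

Step 9
Reactants: 17 TBS-protected diene
Product: 19 C3β/C6β cis-enediol TBS ether (C4=C5 alkene), via endoperoxide 18 (not isolated)
Conditions: O2, tetraphenylporphyrin (cat.), hν (visible), CH2Cl2, −40 °C; then thiourea, MeOH, rt
Reagents that add atoms: dioxygen O=O
Why: Singlet-oxygen [4+2] cycloaddition to the cisoid ring diene should occur on the β face, away from the α substituents at C1 and C2, which sets C3 and C6, and thiourea then reduces the O–O bond to the cis-enediol without touching the alkene.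

Step 10
Reactants: 19 cis-enediol TBS ether
Product: 21 C3β/C4β/C5β/C6β tetraol TBS ether, via osmate ester 20 (not isolated)
Conditions: OsO4 (1.05 equiv), TMEDA (1.1 equiv), CH2Cl2, −78 °C; then aq. Na2SO3, THF, 60 °C
Reagents that add atoms: osmium tetroxide O=[Os](=O)(=O)=O
Why: In this hydroxyl-directed dihydroxylation the OsO4·TMEDA complex is hydrogen-bonded by the two β allylic hydroxyls and delivers both oxygens to the β face of C4=C5 (the α face is also the more hindered one), which sets C4 and C5 cis to the existing oxygens.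

Step 11
Reactants: 21 tetraol TBS ether
Product: 22 C4,C6-diacetate of 21 (C3 and C5 tertiary hydroxyls free)
Conditions: Ac2O, pyridine, DMAP (cat.), CH2Cl2, 0 °C → rt
Reagents that add atoms: acetic anhydride CC(=O)OC(C)=O
Why: DMAP-catalysed acetylation differentiates secondary from tertiary alcohols, so only the C4 and C6 hydroxyls should be esterified at room temperature.

Step 12
Reactants: 22 diacetate TBS ether
Product: 23 primary alcohol (C1 CH2OH; C4,C6 diacetate; C3,C5 diol)
Conditions: HF·pyridine, pyridine, THF, 0 °C → rt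
Reagents that add atoms: none
Why: Acidic fluoride desilylation removes the primary TBS ether without generating alkoxides, so acetate migration and hydrolysis should be avoided.

Step 13
Reactants: 23 primary alcohol
Product: 24 ring aldehyde (C1 CHO)
Conditions: Dess–Martin periodinane, NaHCO3, CH2Cl2, 0 °C → rt; used at once
Reagents that add atoms: none
Why: Dess–Martin oxidation under bicarbonate buffer is mild enough for a β-acetoxy aldehyde with an epimerisable α centre and leaves tertiary alcohols untouched.

Step 14
Reactants: 24 ring aldehyde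
Product: 25 (E)-enal (ring C1–CH=C(Me)–CHO)
Conditions: Ph3P=C(Me)CHO (1.5 equiv), toluene, 80 °C
Reagents that add atoms: 2-(triphenylphosphoranylidene)propanal CC(C=O)=P(c1ccccc1)(c1ccccc1)c1ccccc1
Why: Wittig olefination with the formyl-stabilised ylide is base-free and E-selective, giving the trisubstituted Ca=Cb alkene with C1 and Cc trans.

Step 15
Reactants: 25 (E)-enal
Product: 26 (E,E)-dienyl iodide (ring C1–CH=C(Me)–CH=CHI)
Conditions: CrCl2 (8 equiv), CHI3 (2.5 equiv), THF/dioxane, 0 °C → rt, dark
Reagents that add atoms: iodoform IC(I)I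
Why: Takai olefination converts the enal into the E-iodoalkene under non-basic conditions that tolerate acetates and free tertiary alcohols.

Step 16
Reactants: 27 diethyl methylmalonate
Product: 28 diethyl 2-(diiodomethyl)-2-methylmalonate
Conditions: NaH, Et2O, reflux; then CHI3, reflux
Reagents that add atoms: iodoform IC(I)I
Why: C-Alkylation of the malonate sodium enolate with iodoform installs the diiodomethyl group.

Step 17
Reactants: 28 diiodomethyl malonate
Product: 29 (E)-3-iodo-2-methylacrylic acid
Conditions: KOH, EtOH/H2O, reflux; then aq. HCl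
Reagents that add atoms: none
Why: Saponification followed by decarboxylative elimination of iodide (a Grob-type fragmentation) gives the thermodynamically favoured E-iodoacrylic acid.

Step 18
Reactants: 29 (E)-3-iodo-2-methylacrylic acid; 30 methyl 2-methyl-3-oxopentanoate
Product: 33 methyl (E)-7-iodo-2,4,6-trimethyl-3,5-dioxohept-6-enoate, via acyl imidazolide 31 (not isolated), via ketoester dianion 32 (not isolated)
Conditions: 29, CDI, THF, rt; separately 30, NaH then n-BuLi, THF, 0 °C; add 31 to 32 (2.2 equiv), −78 → 0 °C; 1 M HCl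
Reagents that add atoms: none
Why: Claisen-type acylation of the γ carbon of the β-ketoester dianion by the acyl imidazolide builds the triketide chain, the terminal carbanion reacting at the acyl carbon in preference to the vinylic iodide.

Step 19
Reactants: 33 triketide ester
Product: 34 4-hydroxy-6-[(E)-1-iodoprop-1-en-2-yl]-3,5-dimethyl-2H-pyran-2-one
Conditions: DBU, toluene, 60 °C
Reagents that add atoms: none
Why: DBU-mediated lactonisation of the enolised triketide (enol O-acylation by the methyl ester) closes the 4-hydroxy-2-pyranone ring.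

Step 20
Reactants: 34 hydroxypyranone
Product: 36 2-[(E)-1-iodoprop-1-en-2-yl]-6-methoxy-3,5-dimethyl-4H-pyran-4-one, via hydroxypyrylium triflate 35 (not isolated)
Conditions: MeOTf, CH2Cl2, rt; aq. NaHCO3
Reagents that add atoms: methyl trifluoromethanesulfonate COS(=O)(=O)C(F)(F)F
Why: Methylation of the neutral hydroxypyranone with a hard methylating agent occurs on the lactone carbonyl oxygen to give a 4-hydroxy-2-methoxypyrylium salt, which on deprotonation is the 2-methoxy-4-pyranone and not the isomeric 4-methoxy-2-pyranone.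

Step 21
Reactants: 36 pyranone alkenyl iodide
Product: 37 2-methoxy-3,5-dimethyl-6-[(E)-1-(trimethylstannyl)prop-1-en-2-yl]-4H-pyran-4-one
Conditions: (Me3Sn)2 (1.5 equiv), Pd(PPh3)4 (5 mol%), toluene, 90 °C
Reagents that add atoms: hexamethylditin C[Sn](C)(C)[Sn](C)(C)C
Why: Pd(PPh3)4-catalysed stannylation of an alkenyl iodide with hexamethylditin proceeds with retention of the E geometry.

Step 22
Reactants: 26 (E,E)-dienyl iodide; 37 pyranone alkenylstannane
Product: 38 Amaurone B
Conditions: PdCl2(MeCN)2 (10 mol%), DMF, rt, dark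
Reagents that add atoms: none
Why: Stille cross-coupling of the dienyl iodide with the alkenylstannane is neutral, proceeds with retention at both alkenes and tolerates the acetates, the free tertiary alcohols and the pyranone, giving the all-E triene.

**Compound list**

1 | propargyl alcohol | C#CCO | starting material
2 | cyclic (Z)-alkenylmagnesium alkoxide (4-methyl-2,5-dihydro-1,2-oxamagnesole) | CC1=C[Mg]OC1 | intermediate
3 | (Z)-3-iodo-2-methylprop-2-en-1-ol | OC/C(C)=C\I | intermediate
4 | (Z)-3-iodo-2-methylprop-2-enal | O=C/C(C)=C\I | intermediate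
5 | (R)-4-benzyl-2-oxazolidinone | O=C1OC[C@@H](Cc2ccccc2)N1 | starting material
6 | diethylphosphonoacetic acid | CCOP(=O)(OCC)CC(=O)O | starting material
7 | diethylphosphonoacetic pivalic anhydride | CCOP(=O)(OCC)CC(=O)OC(=O)C(C)(C)C | intermediate
8 | diethyl {2-[(4R)-4-benzyl-2-oxo-1,3-oxazolidin-3-yl]-2-oxoethyl}phosphonate | CCOP(=O)(OCC)CC(=O)N1C(=O)OC[C@H]1Cc1ccccc1 | intermediate
9 | (4R)-4-benzyl-3-[(2E,4Z)-5-iodo-4-methylpenta-2,4-dienoyl]-1,3-oxazolidin-2-one | I/C=C(C)\C=C\C(=O)N1C(=O)OC[C@H]1Cc1ccccc1 | intermediate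
10 | but-2-yne | CC#CC | starting material
11 | (E)-but-2-en-2-ylzirconocene chloride (Cp drawn σ-bonded) | C/C=C(\C)[Zr](Cl)(C1C=CC=C1)C1C=CC=C1 | intermediate
12 | (E)-but-2-en-2-ylzinc chloride | C/C=C(\C)[Zn]Cl | intermediate
13 | (4R)-4-benzyl-3-[(2E,4Z,6E)-4,6-dimethylocta-2,4,6-trienoyl]-1,3-oxazolidin-2-one | C/C=C(C)/C=C(C)\C=C\C(=O)N1C(=O)OC[C@H]1Cc1ccccc1 | intermediate
14 | O,O'-dimethylaluminium chelate of 13 (cation) with dichlorodimethylaluminate | C/C=C(C)/C=C(C)\C=C\C1=[O+][Al-](C)(C)[O+]=C2OC[C@@H](Cc3ccccc3)N12.C[Al-](C)(Cl)Cl | intermediate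
15 | (4R)-4-benzyl-3-{[(1S,6S)-3,5,6-trimethylcyclohexa-2,4-dien-1-yl]carbonyl}-1,3-oxazolidin-2-one (acyl and C2 methyl cis) | O=C(N1C(=O)OC[C@H]1Cc1ccccc1)[C@@H]2[C@H](C)C(C)=CC(C)=C2 | intermediate
16 | [(1S,6S)-3,5,6-trimethylcyclohexa-2,4-dien-1-yl]methanol | OC[C@@H]1[C@H](C)C(C)=CC(C)=C1 | intermediate
17 | tert-butyl(dimethyl){[(1S,6S)-3,5,6-trimethylcyclohexa-2,4-dien-1-yl]methoxy}silane | CC(C)(C)[Si](C)(C)OC[C@@H]1[C@H](C)C(C)=CC(C)=C1 | intermediate
18 | endoperoxide: O–O bridge from C3 to C6 on the β face, C4=C5 alkene, C1 CH2OTBS and C2 methyl α (2,3-dioxabicyclo[2.2.2]oct-5-ene) | CC(C)(C)[Si](C)(C)OC[C@@H]1[C@H](C)[C@@]2(C)OO[C@@H]1C(C)=C2 | intermediate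
19 | cis-enediol: C3β-OH (tertiary), C6β-OH, C4=C5 alkene, C1α CH2OTBS, C2α methyl | CC(C)(C)[Si](C)(C)OC[C@@H]1[C@H](C)[C@@](C)(O)C=C(C)[C@H]1O | intermediate
20 | cyclic C4,C5 β-osmate ester of 19 with TMEDA on osmium | CC(C)(C)[Si](C)(C)OC[C@@H]1[C@H](C)[C@@](C)(O)[C@@H](O2)[C@@](C)(O[Os-2]23(=O)(=O)[N+](C)(C)CC[N+]3(C)C)[C@H]1O | intermediate
21 | tetraol: C3β, C4β, C5β, C6β hydroxyls, C1α CH2OTBS, C2α methyl | CC(C)(C)[Si](C)(C)OC[C@@H]1[C@H](C)[C@@](C)(O)[C@@H](O)[C@@](C)(O)[C@H]1O | intermediate
22 | C4,C6-diacetate of 21 | CC(C)(C)[Si](C)(C)OC[C@@H]1[C@H](C)[C@@](C)(O)[C@@H](OC(C)=O)[C@@](C)(O)[C@H]1OC(C)=O | intermediate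
23 | primary alcohol: C1α CH2OH, C4β and C6β acetates, C3β and C5β hydroxyls | OC[C@@H]1[C@H](C)[C@@](C)(O)[C@@H](OC(C)=O)[C@@](C)(O)[C@H]1OC(C)=O | intermediate
24 | ring aldehyde: C1α CHO, otherwise as 23 | O=C[C@@H]1[C@H](C)[C@@](C)(O)[C@@H](OC(C)=O)[C@@](C)(O)[C@H]1OC(C)=O | intermediate
25 | (E)-2-methyl-3-(ring-C1)prop-2-enal, ring as in 24 | O=C/C(C)=C/[C@@H]1[C@H](C)[C@@](C)(O)[C@@H](OC(C)=O)[C@@](C)(O)[C@H]1OC(C)=O | intermediate
26 | (1E,3E)-4-iodo-2-methylbuta-1,3-dien-1-yl at ring C1, ring as in 24 | I/C=C/C(C)=C/[C@@H]1[C@H](C)[C@@](C)(O)[C@@H](OC(C)=O)[C@@](C)(O)[C@H]1OC(C)=O | intermediate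
27 | diethyl methylmalonate | CCOC(=O)C(C)C(=O)OCC | starting material
28 | diethyl 2-(diiodomethyl)-2-methylmalonate | CCOC(=O)C(C)(C(I)I)C(=O)OCC | intermediate
29 | (E)-3-iodo-2-methylacrylic acid | OC(=O)/C(C)=C/I | intermediate
30 | methyl 2-methyl-3-oxopentanoate | CCC(=O)C(C)C(=O)OC | starting material
31 | (E)-1-(1H-imidazol-1-yl)-3-iodo-2-methylprop-2-en-1-one | O=C(/C(C)=C/I)n1ccnc1 | intermediate
32 | sodium lithium dienolate (dianion) of 30 | [Na+].[Li+].CC=C([O-])C(C)=C([O-])OC | intermediate
33 | methyl (E)-7-iodo-2,4,6-trimethyl-3,5-dioxohept-6-enoate (mixture of epimers and enol forms) | COC(=O)C(C)C(=O)C(C)C(=O)/C(C)=C/I | intermediate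
34 | 4-hydroxy-6-[(E)-1-iodoprop-1-en-2-yl]-3,5-dimethyl-2H-pyran-2-one | O=c1oc(/C(C)=C/I)c(C)c(O)c1C | intermediate
35 | 4-hydroxy-6-[(E)-1-iodoprop-1-en-2-yl]-2-methoxy-3,5-dimethylpyrylium triflate | COc1[o+]c(/C(C)=C/I)c(C)c(O)c1C.[O-]S(=O)(=O)C(F)(F)F | intermediate
36 | 2-[(E)-1-iodoprop-1-en-2-yl]-6-methoxy-3,5-dimethyl-4H-pyran-4-one | COc1oc(/C(C)=C/I)c(C)c(=O)c1C | intermediate
37 | 2-methoxy-3,5-dimethyl-6-[(E)-1-(trimethylstannyl)prop-1-en-2-yl]-4H-pyran-4-one | COc1oc(/C(C)=C/[Sn](C)(C)C)c(C)c(=O)c1C | intermediate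
38 | Amaurone B | COc1oc(/C(C)=C/C=C/C(C)=C/[C@@H]2[C@H](C)[C@@](C)(O)[C@@H](OC(C)=O)[C@@](C)(O)[C@H]2OC(C)=O)c(C)c(=O)c1C | target

**Step count**

Total: 22 steps. Longest linear sequence: 15 steps (steps 1, 2, 4–15 and 22, from propargyl alcohol); the pyranone branch is 7 steps (16–22) and the phosphonate is 1 step (3).

**Steps most likely to fail**

Step 6 (bears the label "Proposed new method:"). The closure may be too slow under the Lewis acid. The Lewis acid may instead isomerise the 4Z olefin or transfer a methyl group in conjugate fashion. The chelate may also discriminate the two helical transition states only weakly, or in the opposite sense. Fallback, known chemistry, from 13 back to 15: 13 would be heated without Lewis acid (toluene, 80–100 °C, argon), where orbital symmetry still allows only the cis ring. This should give 15 together with its ring diastereomer (4R)-4-benzyl-3-{[(1R,6R)-3,5,6-trimethylcyclohexa-2,4-dien-1-yl]carbonyl}-1,3-oxazolidin-2-one F1. The two imides are diastereomers and would be separated by chromatography or crystallisation, the auxiliary serving as a covalent resolving group, and 15 then enters step 7.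

Step 14. The Wittig reaction of the hindered aldehyde is slow, and at 80 °C the C6 acetate may be lost by β-elimination or C1 may epimerise. Fallback from 21 back to 25, with the acetates installed only after the olefination:
- 21 would be converted with 2,2-dimethoxypropane and CSA into the C3,C4:C5,C6 bis-acetonide TBS ether F2.
- TBAF would give the primary alcohol F3, and Dess–Martin oxidation the aldehyde F4, whose β-oxygen is now a poor leaving group.
- The same Wittig reagent would give the bis-acetonide enal F5.
- Aqueous acetic acid would release the tetraol enal F6.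
- Ac2O/pyridine/DMAP would acetylate the two secondary hydroxyls to give 25.

Step 10. Hydrogen-bond delivery may be incomplete because one directing hydroxyl is tertiary and both are crowded, so osmylation could occur partly on the α face. Fallback from 17 back to 21, using steric control in the bicycle instead of hydrogen bonding:
- 17 would be photo-oxygenated as in step 9 but the endoperoxide 18 isolated.
- OsO4 (cat.)/NMO would dihydroxylate the C4=C5 bridge of 18 from the side of the peroxide bridge, because the other face lies under the C1 and C2 substituents, giving the endoperoxide β-diol F7.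
- Thiourea in MeOH would reduce the O–O bond to give 21.

**Further compounds**

F1 | step 6 | (4R)-4-benzyl-3-{[(1R,6R)-3,5,6-trimethylcyclohexa-2,4-dien-1-yl]carbonyl}-1,3-oxazolidin-2-one | O=C(N1C(=O)OC[C@H]1Cc1ccccc1)[C@H]2[C@@H](C)C(C)=CC(C)=C2
F2 | step 14 | C3,C4:C5,C6 bis-acetonide of 21 (TBS ether) | CC(C)(C)[Si](C)(C)OC[C@@H]1[C@H](C)[C@@]3(C)OC(C)(C)O[C@H]3[C@@]4(C)OC(C)(C)O[C@H]41
F3 | step 14 | bis-acetonide primary alcohol | OC[C@@H]1[C@H](C)[C@@]3(C)OC(C)(C)O[C@H]3[C@@]4(C)OC(C)(C)O[C@H]41
F4 | step 14 | bis-acetonide aldehyde | O=C[C@@H]1[C@H](C)[C@@]3(C)OC(C)(C)O[C@H]3[C@@]4(C)OC(C)(C)O[C@H]41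
F5 | step 14 | bis-acetonide (E)-enal | O=C/C(C)=C/[C@@H]1[C@H](C)[C@@]3(C)OC(C)(C)O[C@H]3[C@@]4(C)OC(C)(C)O[C@H]41
F6 | step 14 | tetraol (E)-enal | O=C/C(C)=C/[C@@H]1[C@H](C)[C@@](C)(O)[C@@H](O)[C@@](C)(O)[C@H]1O
F7 | step 10 | endoperoxide C4β,C5β-diol (TBS ether) | CC(C)(C)[Si](C)(C)OC[C@@H]1[C@H](C)[C@@]2(C)OO[C@@H]1[C@](C)(O)[C@@H]2O
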